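**Strategy.** Oxane numbering: O1, C2 carries the acrylic acid, C5 the side chain, C6 is the ring CH2. The O1–C6H2 unit is read as one molecule of formaldehyde inserted between C5 and C2, which are 1,4-related and cis. With C3=C4 unsaturated, this is the retron of an oxa-Diels–Alder reaction of an E,E-diene. The carboxyl carbon, lowered to an aldehyde, is conjugated with that diene in a linear 2,4-dienal, so a chiral secondary amine can raise its HOMO as a trienamine. One operation then forms C5–C6 and O1–C2, closes the ring and sets both stereocentres; a second formaldehyde adds the future exo-methylene carbon in the same flask. The precursor is an acyclic C22 pentaenal made from farnesyl bromide in two steps.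

Key step: step 3

Remark: the centre created at C-2 of the three-carbon acid chain in step 3 forms as a mixture of epimers and is drawn without configuration; step 5 turns it into the sp2 carbon of the acrylic acid.

**Step 1**
Reactants: 1 (2E,6E)-1-bromo-3,7,11-trimethyldodeca-2,6,10-triene (E,E-farnesyl bromide); 2 but-3-en-1-ylmagnesium bromide
Product: 3 (6E,10E)-7,11,15-trimethylhexadeca-1,6,10,14-tetraene
Conditions: Li2CuCl4 (3 mol%), THF, −78 °C to 0 °C
Reagents that add atoms: none
Why: Copper-catalysed cross-coupling of a primary alkyl Grignard reagent with an allylic bromide should take place at the unhindered primary carbon of 1 and not at the tertiary γ-carbon, so four carbons are added and both E olefins are kept; no stereocentre is formed.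

**Step 2**
Reactants: 3 (6E,10E)-7,11,15-trimethylhexadeca-1,6,10,14-tetraene; 4 (2E,4E)-hexa-2,4-dienal
Product: 5 (2E,4E,9E,13E)-10,14,18-trimethylnonadeca-2,4,9,13,17-pentaenal
Conditions: second-generation Grubbs catalyst (5 mol%), 4 (4 equiv), CH2Cl2, 40 °C
Reagents that add atoms: none
Why: Olefin cross-metathesis: the monosubstituted olefin of 3 is the only fast-reacting one, the trisubstituted chain olefins and the aldehyde-deactivated C2=C3 bond of 4 react far more slowly, so the methyl-bearing terminus of 4 is exchanged for the chain and propene escapes; the geometry of the new olefin does not matter because both olefins of 5 become single bonds in trienamine 7.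

**Step 3**
Reactants: 5 (2E,4E,9E,13E)-10,14,18-trimethylnonadeca-2,4,9,13,17-pentaenal; 6 formaldehyde (two molecules are incorporated)
Product: 10 3-hydroxy-2-[(2R,5R)-5-[(3E,7E)-4,8,12-trimethyltrideca-3,7,11-trien-1-yl]-5,6-dihydro-2H-pyran-2-yl]propanoic acid, via trienamine 7 (not isolated), via cycloadduct aldehyde 8 (not isolated), via hydroxymethyl aldehyde 9 (not isolated)
Conditions: (S)-2-[diphenyl(trimethylsilyloxy)methyl]pyrrolidine (20 mol%), 37% aq. CH2O (5 equiv), toluene, pH 7 phosphate buffer, rt; then NaClO2, NaH2PO4, 2-methyl-2-butene, tBuOH/H2O, 0 °C to rt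
Reagents that add atoms: sodium chlorite, [O-]Cl=O.[Na+]
Why: Proposed new method: the amine condenses with 5 and the iminium ion loses its ε-proton to give the all-E trienamine 7, whose HOMO-raised s-cis diene (the future C2=C3–C4=C5 of the ring) should add to the C=O bond of formaldehyde in a polarity-matched, asynchronous oxa-[4+2] cycloaddition in which the nucleophilic ε-carbon takes the carbonyl carbon (bond C5–C6) and the oxygen closes on the β-carbon (bond O1–C2). The closest known reaction types are the [4+2] cycloadditions of trienamines with electron-poor alkenes and with thiocarbonyl compounds, the hetero-Diels–Alder reaction of 1-amino-1,3-dienes with simple aldehydes and the enamine aldol reaction with aqueous formaldehyde. The dihydropyran ring is closed by the cycloaddition itself or, if the bonds form in two stages, by ε-aldol addition followed by 6-exo-trig oxa-Michael closure onto the dienyl iminium ion. Both bonds form on one face of a diene whose two terminal substituents point outward, which makes C2 and C5 cis, and the CPh2(OSiMe3) group of the (S)-catalyst shields one face of the planar trienamine, so that attack on the open face should give the (2R,5R) ring (8 is named 2S only because the ring olefin outranks the CH2CHO group). The step needs ε,β-cycloaddition to win over α-hydroxymethylation of the trienamine and needs the three chain olefins to stay untouched: the first rests on the reversibility of an α-aldol adduct while the cycloadduct is drained irreversibly, the second on the absence of any acid able to activate formaldehyde towards isolated olefins. The enamine released from the cycloaddition is hydroxymethylated by a second formaldehyde (known enamine aldol) to 9, which blocks retro-oxa-Michael epimerisation at C2 and brings in the future methylene carbon, and NaClO2 (Pinnick oxidation) then converts the labile aldehyde into acid 10.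

**Step 4**
Reactants: 10 3-hydroxy-2-[(2R,5R)-5-[(3E,7E)-4,8,12-trimethyltrideca-3,7,11-trien-1-yl]-5,6-dihydro-2H-pyran-2-yl]propanoic acid
Product: 11 3-hydroxy-2-[(2R,5R)-5-[(3E,7E)-4,8,12-trimethyltrideca-3,7,11-trien-1-yl]oxan-2-yl]propanoic acid
Conditions: H2 (1 atm), RhCl(PPh3)3 (10 mol%), benzene/EtOH 1:1, rt
Reagents that add atoms: none
Why: Homogeneous hydrogenation with RhCl(PPh3)3 discriminates strongly by olefin substitution, so the cis-1,2-disubstituted ring olefin should be reduced while the three trisubstituted chain olefins are left; no stereocentre is formed and C2 and C5 cannot epimerise under these neutral conditions.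

**Step 5**
Reactants: 11 3-hydroxy-2-[(2R,5R)-5-[(3E,7E)-4,8,12-trimethyltrideca-3,7,11-trien-1-yl]oxan-2-yl]propanoic acid
Product: 14 rhopaloic acid B, via bis-mesyl intermediate 12 (not isolated), via acrylic mixed anhydride 13 (not isolated)
Conditions: MsCl (2.5 equiv), Et3N, CH2Cl2, −20 °C; DBU, 0 °C to rt; then THF/aq. NaHCO3
Reagents that add atoms: water, O
Why: Dehydration of a β-hydroxy acid by β-elimination: sulfonylation of both OH groups gives primary mesylate and mixed carboxylic–sulfonic anhydride 12, whose activated acyl group allows DBU-induced E1cB loss of mesylate (a far better leaving group than the ring alkoxide at C2, so the oxane stays closed) to 13, and aqueous work-up hydrolyses the anhydride; the epimeric α-centre disappears and C2 and C5 are untouched.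

**Compound list**
1 | (2E,6E)-1-bromo-3,7,11-trimethyldodeca-2,6,10-triene | BrC/C=C(\C)CC/C=C(\C)CCC=C(C)C | starting material
2 | but-3-en-1-ylmagnesium bromide | C=CCC[Mg]Br | starting material
3 | (6E,10E)-7,11,15-trimethylhexadeca-1,6,10,14-tetraene | C=CCCC/C=C(\C)CC/C=C(\C)CCC=C(C)C | intermediate
4 | (2E,4E)-hexa-2,4-dienal | C/C=C/C=C/C=O | starting material
5 | (2E,4E,9E,13E)-10,14,18-trimethylnonadeca-2,4,9,13,17-pentaenal | O=C/C=C/C=C/CCC/C=C(\C)CC/C=C(\C)CCC=C(C)C | intermediate
6 | formaldehyde | C=O | starting material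
7 | (2S)-2-[diphenyl(trimethylsilyloxy)methyl]-1-[(1E,3E,5E,9E,13E)-10,14,18-trimethylnonadeca-1,3,5,9,13,17-hexaen-1-yl]pyrrolidine (trienamine) | C[Si](C)(C)OC(c1ccccc1)(c1ccccc1)[C@@H]1CCCN1/C=C/C=C/C=C/CC/C=C(\C)CC/C=C(\C)CCC=C(C)C | intermediate
8 | 2-[(2S,5R)-5-[(3E,7E)-4,8,12-trimethyltrideca-3,7,11-trien-1-yl]-5,6-dihydro-2H-pyran-2-yl]acetaldehyde (cis) | O=CC[C@H]1C=C[C@@H](CC/C=C(\C)CC/C=C(\C)CCC=C(C)C)CO1 | intermediate
9 | 3-hydroxy-2-[(2R,5R)-5-[(3E,7E)-4,8,12-trimethyltrideca-3,7,11-trien-1-yl]-5,6-dihydro-2H-pyran-2-yl]propanal (both epimers at C-2 of the propanal) | O=CC(CO)[C@H]1C=C[C@@H](CC/C=C(\C)CC/C=C(\C)CCC=C(C)C)CO1 | intermediate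
10 | 3-hydroxy-2-[(2R,5R)-5-[(3E,7E)-4,8,12-trimethyltrideca-3,7,11-trien-1-yl]-5,6-dihydro-2H-pyran-2-yl]propanoic acid (both epimers at C-2 of the acid) | OCC(C(=O)O)[C@H]1C=C[C@@H](CC/C=C(\C)CC/C=C(\C)CCC=C(C)C)CO1 | intermediate
11 | 3-hydroxy-2-[(2R,5R)-5-[(3E,7E)-4,8,12-trimethyltrideca-3,7,11-trien-1-yl]oxan-2-yl]propanoic acid (both epimers at C-2 of the acid) | OCC(C(=O)O)[C@H]1CC[C@@H](CC/C=C(\C)CC/C=C(\C)CCC=C(C)C)CO1 | intermediate
12 | methanesulfonic 3-(methanesulfonyloxy)-2-[(2R,5R)-5-[(3E,7E)-4,8,12-trimethyltrideca-3,7,11-trien-1-yl]oxan-2-yl]propanoic anhydride | CS(=O)(=O)OCC(C(=O)OS(C)(=O)=O)[C@H]1CC[C@@H](CC/C=C(\C)CC/C=C(\C)CCC=C(C)C)CO1 | intermediate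
13 | methanesulfonic 2-[(2R,5R)-5-[(3E,7E)-4,8,12-trimethyltrideca-3,7,11-trien-1-yl]oxan-2-yl]prop-2-enoic anhydride | C=C(C(=O)OS(C)(=O)=O)[C@H]1CC[C@@H](CC/C=C(\C)CC/C=C(\C)CCC=C(C)C)CO1 | intermediate
14 | rhopaloic acid B, 2-[(2R,5R)-5-[(3E,7E)-4,8,12-trimethyltrideca-3,7,11-trien-1-yl]oxan-2-yl]prop-2-enoic acid | C=C(C(=O)O)[C@H]1CC[C@@H](CC/C=C(\C)CC/C=C(\C)CCC=C(C)C)CO1 | target

**Total step count:** 5. **Longest linear sequence:** 5 steps (1 → 3 → 5 → 10 → 11 → 14).

**Steps most likely to fail**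

1. Step 3 (Proposed new method). Formaldehyde may add to the α-carbon of the trienamine, or by a stepwise ε-aldol through the s-trans diene, which cannot close the ring; facial discrimination at the remote diene may also be poor. The fallback uses known chemistry only, sets out from 1 and comes back to the route at 14.
   - Li2CuCl4-catalysed coupling of 1 with [2-(1,3-dioxolan-2-yl)ethyl]magnesium bromide should give 2-[(4E,8E)-5,9,13-trimethyltetradeca-4,8,12-trien-1-yl]-1,3-dioxolane F1. Mild hydrolysis (AcOH, THF, H2O) should give the acid-sensitive aldehyde (5E,9E)-6,10,14-trimethylpentadeca-5,9,13-trienal F2.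
   - Enamine-catalysed α-hydroxymethylation of F2 with aqueous 6 and (R)-2-[diphenyl(trimethylsilyloxy)methyl]pyrrolidine (toluene, pH 7 buffer) sets C5 and should give (2S,5E,9E)-2-(hydroxymethyl)-6,10,14-trimethylpentadeca-5,9,13-trienal F3.
   - In the same flask Ph3P=C=C=O acylates the hydroxyl group to the ester ylide [(2S,5E,9E)-2-formyl-6,10,14-trimethylpentadeca-5,9,13-trien-1-yl] 2-(triphenyl-λ5-phosphanylidene)acetate F4. Intramolecular Wittig olefination then closes (5R)-5-[(3E,7E)-4,8,12-trimethyltrideca-3,7,11-trien-1-yl]-5,6-dihydro-2H-pyran-2-one F5, so the formaldehyde carbon is again joined to C5 and its oxygen to C2 in one flask.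
   - Conjugate reduction with [(Ph3P)CuH]6 should give (5R)-5-[(3E,7E)-4,8,12-trimethyltrideca-3,7,11-trien-1-yl]oxan-2-one F6. DIBAL-H (CH2Cl2, −78 °C) gives the lactol (5R)-5-[(3E,7E)-4,8,12-trimethyltrideca-3,7,11-trien-1-yl]oxan-2-ol F7, and Ac2O, pyridine and DMAP give (5R)-5-[(3E,7E)-4,8,12-trimethyltrideca-3,7,11-trien-1-yl]oxan-2-yl acetate F8.
   - BF3·OEt2 and CH2=CHOSiMe3 (−78 °C) should give 2-[(2R,5R)-5-[(3E,7E)-4,8,12-trimethyltrideca-3,7,11-trien-1-yl]oxan-2-yl]acetaldehyde F9. The nucleophile attacks the half-chair oxocarbenium ion axially with the C5 chain equatorial, which gives the cis isomer under kinetic control.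
   - α-Methylenation (aqueous 6, pyrrolidine, propionic acid) should give 2-[(2R,5R)-5-[(3E,7E)-4,8,12-trimethyltrideca-3,7,11-trien-1-yl]oxan-2-yl]prop-2-enal F10, and Pinnick oxidation gives 14.

2. Step 5. O-alkylation or acyl transfer to a β-lactone may compete with elimination, and base may move the exo-methylene into conjugation with the ring oxygen. The fallback sets out from 11 and comes back at 14. Me3SiCHN2 (toluene/MeOH) gives methyl 3-hydroxy-2-[(2R,5R)-5-[(3E,7E)-4,8,12-trimethyltrideca-3,7,11-trien-1-yl]oxan-2-yl]propanoate F11. MsCl and Et3N give methyl 3-(methanesulfonyloxy)-2-[(2R,5R)-5-[(3E,7E)-4,8,12-trimethyltrideca-3,7,11-trien-1-yl]oxan-2-yl]propanoate F12. DBU eliminates through the ester enolate, with no lactone pathway open, to methyl 2-[(2R,5R)-5-[(3E,7E)-4,8,12-trimethyltrideca-3,7,11-trien-1-yl]oxan-2-yl]prop-2-enoate F13. LiOH in THF/H2O gives 14.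

3. Step 2. Metathesis at the terminal isopropylidene olefin would truncate the chain, 3 may homodimerise, and the dienal-derived ruthenium alkylidene may turn over slowly. The fallback sets out from 1 and comes back at 5. Acetal F1 and aldehyde F2 are made from 1 exactly as in the first fallback. Wittig reaction of F2 with Ph3P=CHCHO (toluene, 80 °C) should give (2E,7E,11E)-8,12,16-trimethylheptadeca-2,7,11,15-tetraenal F14, and a second Wittig reaction with the same ylide gives 5.

**Further compounds**
F1 | step 3 | 2-[(4E,8E)-5,9,13-trimethyltetradeca-4,8,12-trien-1-yl]-1,3-dioxolane | C1COC(O1)CCC/C=C(\C)CC/C=C(\C)CCC=C(C)C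
F2 | step 3 | (5E,9E)-6,10,14-trimethylpentadeca-5,9,13-trienal | O=CCCC/C=C(\C)CC/C=C(\C)CCC=C(C)C
F3 | step 3 | (2S,5E,9E)-2-(hydroxymethyl)-6,10,14-trimethylpentadeca-5,9,13-trienal | O=C[C@@H](CC/C=C(\C)CC/C=C(\C)CCC=C(C)C)CO
F4 | step 3 | [(2S,5E,9E)-2-formyl-6,10,14-trimethylpentadeca-5,9,13-trien-1-yl] 2-(triphenyl-λ5-phosphanylidene)acetate | O=C[C@@H](CC/C=C(\C)CC/C=C(\C)CCC=C(C)C)COC(=O)C=P(c1ccccc1)(c1ccccc1)c1ccccc1
F5 | step 3 | (5R)-5-[(3E,7E)-4,8,12-trimethyltrideca-3,7,11-trien-1-yl]-5,6-dihydro-2H-pyran-2-one | O=C1C=C[C@@H](CC/C=C(\C)CC/C=C(\C)CCC=C(C)C)CO1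
F6 | step 3 | (5R)-5-[(3E,7E)-4,8,12-trimethyltrideca-3,7,11-trien-1-yl]oxan-2-one | O=C1CC[C@@H](CC/C=C(\C)CC/C=C(\C)CCC=C(C)C)CO1
F7 | step 3 | (5R)-5-[(3E,7E)-4,8,12-trimethyltrideca-3,7,11-trien-1-yl]oxan-2-ol (both anomers) | OC1CC[C@@H](CC/C=C(\C)CC/C=C(\C)CCC=C(C)C)CO1
F8 | step 3 | (5R)-5-[(3E,7E)-4,8,12-trimethyltrideca-3,7,11-trien-1-yl]oxan-2-yl acetate (both anomers) | CC(=O)OC1CC[C@@H](CC/C=C(\C)CC/C=C(\C)CCC=C(C)C)CO1
F9 | step 3 | 2-[(2R,5R)-5-[(3E,7E)-4,8,12-trimethyltrideca-3,7,11-trien-1-yl]oxan-2-yl]acetaldehyde | O=CC[C@H]1CC[C@@H](CC/C=C(\C)CC/C=C(\C)CCC=C(C)C)CO1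
F10 | step 3 | 2-[(2R,5R)-5-[(3E,7E)-4,8,12-trimethyltrideca-3,7,11-trien-1-yl]oxan-2-yl]prop-2-enal | C=C(C=O)[C@H]1CC[C@@H](CC/C=C(\C)CC/C=C(\C)CCC=C(C)C)CO1
F11 | step 5 | methyl 3-hydroxy-2-[(2R,5R)-5-[(3E,7E)-4,8,12-trimethyltrideca-3,7,11-trien-1-yl]oxan-2-yl]propanoate (both epimers at C-2 of the ester) | COC(=O)C(CO)[C@H]1CC[C@@H](CC/C=C(\C)CC/C=C(\C)CCC=C(C)C)CO1
F12 | step 5 | methyl 3-(methanesulfonyloxy)-2-[(2R,5R)-5-[(3E,7E)-4,8,12-trimethyltrideca-3,7,11-trien-1-yl]oxan-2-yl]propanoate | COC(=O)C(COS(C)(=O)=O)[C@H]1CC[C@@H](CC/C=C(\C)CC/C=C(\C)CCC=C(C)C)CO1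
F13 | step 5 | methyl 2-[(2R,5R)-5-[(3E,7E)-4,8,12-trimethyltrideca-3,7,11-trien-1-yl]oxan-2-yl]prop-2-enoate | COC(=O)C(=C)[C@H]1CC[C@@H](CC/C=C(\C)CC/C=C(\C)CCC=C(C)C)CO1
F14 | step 2 | (2E,7E,11E)-8,12,16-trimethylheptadeca-2,7,11,15-tetraenal | O=C/C=C/CCC/C=C(\C)CC/C=C(\C)CCC=C(C)C
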